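# Proposed total synthesis of DMGF (7,7''-di-O-methylagathisflavone) by cyclobutenone–ynol ether benzannulation

## The problem

DMGF is made of two genkwanin units (5,4'-dihydroxy-7-methoxyflavone). They are joined by one bond from C6 of unit 1 to C8 of unit 2, so two chromen-4-one bicycles, each with a 4-hydroxyphenyl ring B at C2, hang on a single biaryl bond. That bond has four ortho substituents: C5–OH and C7–OMe of unit 1, and C7–OMe and the ring-oxygen carbon C8a of unit 2. Direct aryl–aryl coupling is therefore the least attractive way to form it. There is no sp3 stereocentre; the only stereogenic element is the hindered axis, whose configuration is not specified, so nothing has to be relayed. The real selectivity problem is telling oxygens apart. Each ring A is a phloroglucinol whose three oxygens must become a methyl ether, a chelated hydroxyl and the pyranone oxygen, and unit 1 closes its pyranone through the oxygen para to the axis whereas unit 2 uses the oxygen ortho to it. An aryl ketone flanked by two free hydroxyls could close either way and scramble the 6- and 8-linkage, and hot protic acid can do the same later by Wessely–Moser ring opening; each ring may therefore show only one free hydroxyl when its pyranone closes. The four phenols are best released last under mild aprotic conditions that spare the two C7 methyl ethers, and the ynol ether met on the way is acid-labile. The enabling feature lies in ring A of unit 2: C8 sits between C8a (oxygen) and C7 (methoxyl), C5 is oxygenated, and C6 and C4a carry hydrogen. This 1-hydroxy-2-aryl-3-methoxy-5-alkoxy pattern is what forms when the carbonyl carbon of a 3-alkoxy vinylketene and the oxygen-bearing carbon of an ynol ether end up on either side of the aryl-bearing alkyne carbon.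

## Retrosynthesis

**Release of the phenols (19 ⇒ 18).** The last step should break only O–alkyl bonds.
- Four bonds are cut: the peri ethers at C5 of both units and the two ring B ethers.
- In 18 these are a methyl ether (unit 1 C5), an ethyl ether (unit 2 C5) and two isopropyl ethers. The C7 oxygens already carry their final methyl groups.
- Peri ethers are activated by chelation to the C4 carbonyl and isopropyl ethers by easy ionisation. The C7 methyl ethers have neither activation, so one chelating Lewis acid is asked to distinguish the classes.
- Benzyl groups on ring B would cost a second operation.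
- 18 has the same skeleton as 19 but no free phenol to oxidise.

**Both pyranones at once (18 ⇒ 17 ⇒ 15 + 16).** Rings B and C are identical in the two units, so they are cut in parallel.
- Cutting O1–C2 in each unit leads to bichalcone 17. Cutting C2=C3 in each unit leads to diketone 15 and two molecules of aldehyde 16.
- The neighbouring cut, C2–C3 as an acyl transfer (Baker–Venkataraman), needs one more operation and ends in an acid cyclodehydration. It is kept in reserve.
- About half of the carbon atoms and four of the six rings are removed.
- The forward closure requires that each enone finds a single ortho hydroxyl. In 17 this holds because C5 is still an ether in both units.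

**Two acetyl groups (15 ⇒ 13).** C4–C4a is cut in both units to give biphenyldiol 13.
- Acylating unit 2 while unit 1 stays masked was weighed and dropped. The masked ring is a trialkoxybenzene at least as nucleophilic as the ring to be acylated, and it has no hydroxyl to steer the electrophile.
- With both hydroxyls free, the competitor becomes the second substrate, each ring has its own directing group, and the endgame is halved.
- The forward reaction must be ortho-selective. Unit 2 offers one open ortho site (C4a) and one para rival (C6). Unit 1 offers two equivalent ortho sites, and its para position is blocked by the axis.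

**Unmasking unit 1 (13 ⇒ 12).** Only the O–benzyl bond is cut. Benzyl is chosen because it tolerates organozinc chemistry and prolonged heating, and it leaves under neutral hydrogenolysis that touches no methyl or ethyl ether.

**Ring A of unit 2 (12 ⇒ 6 + 7).** C8–C8a and C6–C7 are cut; C4a–C8a is broken and re-formed during the reaction.
- A cut at the axis would demand a halogenated phloroglucinol with three different oxygen substituents, made by selective alkylation, and then a tetra-ortho-substituted cross-coupling.
- The benzannulation gives each oxygen its own origin: the hydroxyl comes from the ketone of 7, the ethoxyl from its enol ether, and the methoxyl from ynol ether 6.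
- The precursors are a four-carbon ring and a monoaryl alkyne.
- The forward reaction has to be regioselective in the ketene–alkyne addition, and both partners have to survive the temperature.

**The future biaryl bond (6 ⇒ 2 + 3).** The aryl–alkynyl bond of 6, which later becomes the C6–C8 axis, is cut to aryl bromide 2 and a methoxyethynyl metal.
- The methoxyethynyl metal is drawn from chloroacetal 3 by double elimination through 4 and 5.
- An sp-carbon nucleophile is slim, so the two ortho methoxyls matter only in the oxidative addition, and that can be handled by ligand choice.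
- A methyl rather than an ethyl ynol ether is needed so that no retro-ene loss of alkene can occur on heating.

**Protection (2 ⇒ 1).** The O–benzyl bond is cut back to bromophenol 1. Its symmetry (two equivalent methoxyls, two equivalent ring hydrogens) is what makes the later acylation of unit 1 unambiguous.

## Roads not taken

**Alternative 1:**
- *Cut:* both rings A are opened at once. C5–C6 of unit 1 and C8–C8a of unit 2 are broken, and the biaryl bond becomes the central CH2–CH2 bond of the acyclic chain dimethyl (4E,8E)-5,8-dimethoxy-3,10-dioxododeca-4,8-dienedioate A2.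
- *Forward key step:* excess base would make each central carbon attack the ester six atoms away. Double Claisen closure and enolisation would give 6,6'-dimethoxybiphenyl-2,2',4,4'-tetraol A1.
- *Merits:* the hindered bond begins as an unhindered sp3–sp3 bond, which is as good an answer to the steric problem as the aryl–alkyne bond of 6. Two rings arise in one operation from a cheap symmetric chain, and up to the biaryl stage this road is shorter than 1 → 13.
- *Weak points in the closure:* the carbons that must attack are gamma positions of vinylogous esters, while the first protons removed are those of the two beta-keto ester methylenes. A polyanion is therefore required, and O-closure to pyranones or aldol-type closure competes.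
- *Weak point for this target:* A1 is C2-symmetric with four free hydroxyls, yet DMGF uses its halves in opposite senses. Acylation would fall between two hydroxyls on each ring, and each ketone could then close on either neighbour. 6,6-, 6,8- and 8,8-linked isomers would all be expected unless the two identical rings are protected in opposite ways.
- *Comparison:* the chosen plan makes one ring at a time. In return, 12 leaves the key step with one free hydroxyl, one ethyl ether, one benzyl ether and methyl ethers exactly where they are wanted.

**Alternative 2:**
- *Cut:* the C6–C8 bond itself, between two finished flavones. 4'-Benzyloxy-5-hydroxy-6-iodo-7-methoxyflavone A5 and 4'-benzyloxy-7-hydroxy-8-iodo-5-methoxyflavone A6 would be tied through O5 of unit 1 and O7 of unit 2 as the formaldehyde acetal diiodide A4.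
- *Forward key step:* a zerovalent palladium catalyst and a distannane would stannylate one iodide and couple it with the other. This closes a seven-membered dibenzodioxepine in the bridged biflavone A3.
- *Merits:* this is the most convergent plan. All pyranone chemistry is done on simple monomers, the iodides fix the linkage beyond doubt, and the tether turns an intermolecular tetra-ortho coupling into a ring closure. In convergence and in certainty of the linkage it is better than the chosen route.
- *Weak points:*
  - The mixed acetal has to be made from two different phenols. The C5–OH of A5 is hydrogen-bonded to the carbonyl and flanked by iodine, so symmetric acetals and poor conversion are likely.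
  - Two separate regioselective iodinations need two protecting-group patterns.
  - The bond is still formed by reductive elimination between two di-ortho-substituted aryl groups, with stoichiometric tin, and protodeiodination competes.
  - The tether leaves unit 2 with O7 in the acetal and O5 as a methyl ether. Acetal hydrolysis, selective O7 methylation, peri demethylation and debenzylation must follow.
- *Comparison:* the chosen plan never asks a metal to join two hindered arenes, it needs no tin, and it carries the C7 methyl ethers in their final form from the start.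

**Alternative 3:**
- *Cut:* the pyranone of unit 1 at C8a–O1 and C4a–C4.
- *Forward key step:* fluoride would release the aryne across C4a–C8a from the biaryl silyl triflate A8. The C–O bond of 3-(4-isopropoxyphenyl)propiolic acid A9 would insert to give the ortho-hydroxyaryl ynone A7, one 6-endo cyclisation away from a flavone.
- *Merits:* carbonyl, O1, C2–C3 and ring B arrive together. The C5 methoxyl next to the aryne directs the carboxylate oxygen to the distal carbon C8a and the acyl group to C4a, which is the correct sense. For one pyranone this is shorter than steps 5–7 of the chosen route.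
- *Weak points:*
  - It leaves the central problem untouched. A8 is already a tetra-ortho-substituted biaryl with differentiated oxygens and an adjacent silyl/triflate pair. Making it needs the hindered coupling the other plans avoid, plus several steps of directed silylation.
  - Plain O-arylation by proton transfer competes with insertion.
  - The alkyne and the ready decarboxylation of A9 open further pathways.
  - The key step closes no ring.
  - The pyranone of unit 2 must still be built conventionally after debenzylation, so the two pyranones cannot be made together.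
- *Comparison:* the chosen plan spends its key step on the hard part, the hindered and fully differentiated biaryl, and then pays for both pyranones with three routine two-directional operations.

Key step: step 3

Assumption: 1, 3, 7 and 16 are taken as catalogue chemicals, and because the structure carries no axial descriptor, 15, 17, 18 and 19 are made as racemates about the C6–C8 axis.

## Route

Step 1
Reactants: 1 4-bromo-3,5-dimethoxyphenol
Product: 2 5-(benzyloxy)-2-bromo-1,3-dimethoxybenzene
Conditions: BnBr, K2CO3, DMF, rt
Reagents that add atoms: benzyl bromide, BrCc1ccccc1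
Why: Williamson etherification at the only acidic site; the benzyl group masks the future ring oxygen of unit 1 through the organometallic and thermal steps and leaves later under neutral hydrogenolysis.

Step 2
Reactants: 2 5-(benzyloxy)-2-bromo-1,3-dimethoxybenzene; 3 2-chloro-1,1-dimethoxyethane
Product: 6 5-(benzyloxy)-2-(methoxyethynyl)-1,3-dimethoxybenzene, via lithium methoxyacetylide 4 (not isolated), via methoxyethynylzinc chloride 5 (not isolated)
Conditions: 3, LiNEt2 (3 equiv, from Et2NH and n-BuLi), THF, −10 → 0 °C; ZnCl2, 0 °C; then 2, Pd2(dba)3 (cat.), SPhos (cat.), THF, 55 °C; aq. NaHCO3 work-up, Et3N-deactivated silica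
Reagents that add atoms: none
Why: Double base-induced elimination of the chloroacetal gives the lithium alkoxyacetylide, transmetalation to zinc tames its basicity, and a Negishi alkynylation joins it to the aryl bromide. The bulky electron-rich biarylphosphine is chosen because oxidative addition of zerovalent palladium to a di-ortho-methoxylated, electron-rich C–Br bond is the slow event, whereas the slim sp-carbon nucleophile meets little hindrance. Non-acidic work-up protects the ynol ether from hydration.

Step 3
Reactants: 6 5-(benzyloxy)-2-(methoxyethynyl)-1,3-dimethoxybenzene; 7 3-ethoxycyclobut-2-en-1-one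
Product: 12 2-(4-benzyloxy-2,6-dimethoxyphenyl)-5-ethoxy-3-methoxyphenol, via ethoxy vinylketene 8 (not isolated), via vinylcyclobutenone adduct 9 (not isolated), via dienylketene 10 (not isolated), via cyclohexadienone 11 (not isolated)
Conditions: 7 (2 equiv, in portions), toluene (0.5 M), 80 °C then 120 °C, sealed tube, Ar
Reagents that add atoms: none
Why: This is a Danheiser benzannulation of a cyclobutenone with an alkoxyalkyne, a reaction type in which both 3-oxygenated cyclobutenones and 1-alkoxyalkynes are established partners. At 80 °C 7 opens by four-electron conrotatory cleavage of its C1–C4 bond to vinylketene 8, which 6 traps in a [2+2] addition across the ketene C=C bond to give 9. In this addition the aryl-bearing alkyne carbon, made nucleophilic by the methoxy lone pair, bonds to the ketene carbonyl carbon (unit 2 C8–C8a) and the methoxy-bearing carbon bonds to the ketene alpha carbon (C6–C7); this regiochemistry is the only selectivity needed, and the polarised ynol ether secures it because the reverse orientation forgoes oxocarbenium-type stabilisation. At 120 °C 9 reopens reversibly to dienylketene 10, and the isomer whose ethoxyvinyl group points towards the ketene closes ring A of unit 2 by six-electron disrotatory electrocyclisation, joining the vinyl CH2 to the ketene carbon (C4a–C8a). Tautomerisation of dienone 11 to phenol 12 is irreversible and drains all preceding equilibria. No stereocentre results: the sp3 carbon of 9 disappears on reopening, and the new axis is not stereogenic in 12 because the unit 1 ring is symmetric about it. The methyl ynol ether has no beta hydrogen and cannot fragment by a retro-ene path at these temperatures, and the linear alkyne holds the two ortho methoxyls away from the bonding carbon, so a tetra-ortho-substituted biaryl arises without any aryl–aryl coupling.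

Step 4
Reactants: 12 2-(4-benzyloxy-2,6-dimethoxyphenyl)-5-ethoxy-3-methoxyphenol
Product: 13 4-ethoxy-2',6,6'-trimethoxy[1,1'-biphenyl]-2,4'-diol
Conditions: H2 (1 atm), 10% Pd/C, EtOAc–MeOH, rt
Reagents that add atoms: none
Why: Catalytic hydrogenolysis of a benzyl aryl ether; methyl and ethyl ethers and the arene rings are inert, and 13 now shows exactly one free hydroxyl on each ring.

Step 5
Reactants: 13 4-ethoxy-2',6,6'-trimethoxy[1,1'-biphenyl]-2,4'-diol
Product: 15 1,1'-(4-ethoxy-2,4'-dihydroxy-2',6,6'-trimethoxy[1,1'-biphenyl]-3,3'-diyl)diethanone, via bis(acetate) 14 (not isolated)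
Conditions: Ac2O (2.2 equiv), BF3·OEt2 (excess), 80 °C; then ice–water
Reagents that add atoms: acetic anhydride, CC(=O)OC(C)=O
Why: O-acetylation followed by BF3-mediated Fries rearrangement, the standard entry to 2-hydroxy-4,6-dialkoxyacetophenones. In unit 2 the only open ortho position is C4a and in unit 1 the two ortho positions are equivalent, and boron chelation makes the ortho-hydroxy ketone the thermodynamic sink over para attack at unit 2 C6. Each acetyl group deactivates its ring against a second acylation; the axis becomes stereogenic here and 15 is racemic.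

Step 6
Reactants: 15 1,1'-(4-ethoxy-2,4'-dihydroxy-2',6,6'-trimethoxy[1,1'-biphenyl]-3,3'-diyl)diethanone; 16 4-isopropoxybenzaldehyde
Product: 17 (2E,2'E)-1,1'-(4-ethoxy-2,4'-dihydroxy-2',6,6'-trimethoxy[1,1'-biphenyl]-3,3'-diyl)bis[3-(4-isopropoxyphenyl)prop-2-en-1-one]
Conditions: 16 (2.5 equiv), KOH (50% aq.), EtOH, rt; then 1 M HCl
Reagents that add atoms: none
Why: Double Claisen–Schmidt condensation with a non-enolisable aldehyde; dehydration of each aldol under equilibrating conditions gives the conjugated E-enone. The reaction is routine for 2-hydroxy-4,6-dialkoxyacetophenones.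

Step 7
Reactants: 17 (2E,2'E)-1,1'-(4-ethoxy-2,4'-dihydroxy-2',6,6'-trimethoxy[1,1'-biphenyl]-3,3'-diyl)bis[3-(4-isopropoxyphenyl)prop-2-en-1-one]
Product: 18 6-[5-ethoxy-7-methoxy-4-oxo-2-(4-isopropoxyphenyl)-4H-chromen-8-yl]-5,7-dimethoxy-2-(4-isopropoxyphenyl)-4H-chromen-4-one
Conditions: I2 (cat.), DMSO, 130 °C
Reagents that add atoms: none
Why: Iodine/DMSO oxidative cyclisation of 2'-hydroxychalcones to flavones, well used on 4',6'-dialkoxy substrates and on bichalcones. Each enone has one ortho hydroxyl only (C8a–OH), because C5 is still an ether in both units, so O1–C2 can close only in the sense that gives the 6-linkage in unit 1 and the 8-linkage in unit 2.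

Step 8
Reactants: 18 6-[5-ethoxy-7-methoxy-4-oxo-2-(4-isopropoxyphenyl)-4H-chromen-8-yl]-5,7-dimethoxy-2-(4-isopropoxyphenyl)-4H-chromen-4-one
Product: 19 DMGF, 5-hydroxy-6-[5-hydroxy-2-(4-hydroxyphenyl)-7-methoxy-4-oxo-4H-chromen-8-yl]-2-(4-hydroxyphenyl)-7-methoxy-4H-chromen-4-one
Conditions: BCl3 (excess), CH2Cl2, −78 °C → rt; then aq. HCl–MeOH
Reagents that add atoms: none
Why: Chelation-directed Lewis-acid ether cleavage: BCl3 binds each C4 carbonyl together with its peri oxygen and chloride removes the methyl (unit 1) and ethyl (unit 2) groups, while the secondary isopropyl aryl ethers ionise readily under the same reagent. The two C7 methyl ethers are neither chelated nor secondary and should stay, and the aprotic medium avoids Wessely–Moser isomerisation.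

## Compound list

1 | 4-bromo-3,5-dimethoxyphenol | COc1cc(O)cc(OC)c1Br | starting material
2 | 5-(benzyloxy)-2-bromo-1,3-dimethoxybenzene | COc1cc(OCc2ccccc2)cc(OC)c1Br | intermediate
3 | 2-chloro-1,1-dimethoxyethane (chloroacetaldehyde dimethyl acetal) | COC(CCl)OC | starting material
4 | lithium methoxyacetylide | [Li]C#COC | intermediate
5 | methoxyethynylzinc chloride | COC#C[Zn]Cl | intermediate
6 | 5-(benzyloxy)-2-(methoxyethynyl)-1,3-dimethoxybenzene | COC#Cc1c(OC)cc(OCc2ccccc2)cc1OC | intermediate
7 | 3-ethoxycyclobut-2-en-1-one | CCOC1=CC(=O)C1 | starting material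
8 | 3-ethoxybuta-1,3-dien-1-one | C=C(OCC)C=C=O | intermediate
9 | 2-[4-(benzyloxy)-2,6-dimethoxyphenyl]-4-(1-ethoxyvinyl)-3-methoxycyclobut-2-en-1-one (racemic) | C=C(OCC)C1C(=O)C(c2c(OC)cc(OCc3ccccc3)cc2OC)=C1OC | intermediate
10 | (3E)-2-[4-(benzyloxy)-2,6-dimethoxyphenyl]-5-ethoxy-3-methoxyhexa-1,3,5-trien-1-one | O=C=C(c1c(OC)cc(OCc2ccccc2)cc1OC)/C(OC)=C\C(=C)OCC | intermediate
11 | 2-[4-(benzyloxy)-2,6-dimethoxyphenyl]-5-ethoxy-3-methoxycyclohexa-2,4-dien-1-one | CCOC1=CC(OC)=C(c2c(OC)cc(OCc3ccccc3)cc2OC)C(=O)C1 | intermediate
12 | 2-(4-benzyloxy-2,6-dimethoxyphenyl)-5-ethoxy-3-methoxyphenol | CCOc1cc(O)c(-c2c(OC)cc(OCc3ccccc3)cc2OC)c(OC)c1 | intermediate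
13 | 4-ethoxy-2',6,6'-trimethoxy[1,1'-biphenyl]-2,4'-diol | CCOc1cc(O)c(-c2c(OC)cc(O)cc2OC)c(OC)c1 | intermediate
14 | 4-ethoxy-2',6,6'-trimethoxy[1,1'-biphenyl]-2,4'-diyl diacetate | CCOc1cc(OC(C)=O)c(-c2c(OC)cc(OC(C)=O)cc2OC)c(OC)c1 | intermediate
15 | 1,1'-(4-ethoxy-2,4'-dihydroxy-2',6,6'-trimethoxy[1,1'-biphenyl]-3,3'-diyl)diethanone (racemic axis) | CCOc1cc(OC)c(-c2c(OC)c(C(C)=O)c(O)cc2OC)c(O)c1C(C)=O | intermediate
16 | 4-isopropoxybenzaldehyde | CC(C)Oc1ccc(C=O)cc1 | starting material
17 | (2E,2'E)-1,1'-(4-ethoxy-2,4'-dihydroxy-2',6,6'-trimethoxy[1,1'-biphenyl]-3,3'-diyl)bis[3-(4-isopropoxyphenyl)prop-2-en-1-one] (racemic axis) | CCOc1cc(OC)c(-c2c(OC)c(C(=O)/C=C/c3ccc(OC(C)C)cc3)c(O)cc2OC)c(O)c1C(=O)/C=C/c4ccc(OC(C)C)cc4 | intermediate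
18 | 6-[5-ethoxy-7-methoxy-4-oxo-2-(4-isopropoxyphenyl)-4H-chromen-8-yl]-5,7-dimethoxy-2-(4-isopropoxyphenyl)-4H-chromen-4-one (racemic axis) | COc1cc2oc(-c3ccc(OC(C)C)cc3)cc(=O)c2c(OC)c1-c1c(OC)cc(OCC)c2c(=O)cc(-c3ccc(OC(C)C)cc3)oc12 | intermediate
19 | DMGF, 5-hydroxy-6-[5-hydroxy-2-(4-hydroxyphenyl)-7-methoxy-4-oxo-4H-chromen-8-yl]-2-(4-hydroxyphenyl)-7-methoxy-4H-chromen-4-one (racemic axis) | COc1cc2oc(-c3ccc(O)cc3)cc(=O)c2c(O)c1-c1c(OC)cc(O)c2c(=O)cc(-c3ccc(O)cc3)oc12 | target

## Step count and least certain steps

Total step count: 8. Longest linear sequence: 8 (1 → 19).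

**Step 3 (key step).**
- *Risk:* the cyclobutenone is a vinylogous ester and may open sluggishly. At the temperature needed, ketene dimerisation, O-acylation of the product phenol by the ketene and thermal decay of the ynol ether could then outrun the [2+2] addition. The strongly donating trialkoxyaryl group also works slightly against the polarisation of the alkyne and could erode the regioselectivity.
- *Fallback (from 6, back at 12):* the same vinylketene 8 is generated at room temperature by a photochemical Wolff rearrangement instead of thermal ring opening. Ethyl vinyl ether is lithiated with t-BuLi to 1-ethoxyvinyllithium F1, which is acylated with N-methoxy-N-methylacetamide to 3-ethoxybut-3-en-2-one F2. The lithium enolate of F2 is trifluoroacetylated with 2,2,2-trifluoroethyl trifluoroacetate to 5-ethoxy-1,1,1-trifluorohex-5-ene-2,4-dione F3. F3 is treated directly with mesyl azide, Et3N and water (detrifluoroacetylative diazo transfer) to give 1-diazo-3-ethoxybut-3-en-2-one F4. Irradiation of F4 with 6 in CH2Cl2 should form 8 and hence 9 without heating, and a separate thermal stage in toluene then carries 9 through 10 and 11 to 12.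

**Step 2.**
- *Risk:* slow oxidative addition to the hindered, electron-rich bromide would leave the alkynylzinc reagent time to homocouple or decay. The amine and methoxide left from the elimination may slow the catalyst, and hydration of the ynol ether can occur during isolation.
- *Fallback (from 2, back at 6):* the triple bond is made by elimination rather than coupling. Bromine–lithium exchange on 2 (n-BuLi, THF, −78 °C) gives [4-(benzyloxy)-2,6-dimethoxyphenyl]lithium F5. F5 is acylated with N,2-dimethoxy-N-methylacetamide to 1-[4-(benzyloxy)-2,6-dimethoxyphenyl]-2-methoxyethan-1-one F6. Enolisation with KHMDS and triflation with PhNTf2 gives the (Z)-enol triflate F7, and KOt-Bu then induces anti elimination of triflate to give 6. This is the known conversion of alpha-alkoxy ketones into ynol ethers.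

**Step 5.**
- *Risk:* para acylation at unit 2 C6, incomplete acyl migration from the hindered unit 2 acetate, and intermolecular acyl scrambling that leads to over-acylation.
- *Fallback (from 13, back at 18, bypassing steps 5–7):* magnesium-phenoxide-directed ortho-formylation (MgCl2, Et3N, paraformaldehyde, MeCN, reflux; Casnati–Skattebøl reaction) can occur only next to a free hydroxyl and gives the dialdehyde F8. Excess lithium (4-isopropoxyphenyl)acetylide F9, from 1-ethynyl-4-isopropoxybenzene and n-BuLi, adds to both aldehydes to give the bis(propargylic alcohol) F10 as a diastereomer mixture. MnO2 oxidation converges this mixture on the bis(ynone) F11, and DMAP-catalysed 6-endo oxa-Michael cyclisation in DMF gives 18.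

**Step 7.**
- *Risk:* electrophilic iodination at the still electron-rich C6 of unit 2 and C8 of unit 1, and acid-mediated loss of a peri ether before ring closure, which would open the second mode of cyclisation.
- *Fallback (from 15, back at 18):* an oxidant-free Baker–Venkataraman sequence. 4-Isopropoxybenzoyl chloride in pyridine gives the bis(aroyl ester) F12. KOH in pyridine brings about the O-to-C acyl shift to the bis(1,3-diketone) F13. Cyclodehydration with p-TsOH in refluxing toluene gives 18.

**Step 8.**
- *Risk:* chloride attack at the primary ethyl carbon is slower than at methyl, so cleavage of the unit 2 peri ether may lag. Forcing the reaction risks gradual loss of the C7 methyl ethers.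
- *Fallback (from 18, back at 19):* the global cleavage is split into two operations, each matched to one mechanism. MgI2·OEt2 in toluene–THF at reflux, with magnesium chelation and iodide as a far better nucleophile, removes only the two peri alkyl groups to give the 5,5''-dihydroxy-4',4'''-diisopropoxy biflavone F14. Brief BCl3 treatment at −78 → 0 °C then takes off the isopropyl groups alone to give 19.

## Further compounds

F1 | step 3 | 1-ethoxyvinyllithium | [Li]C(=C)OCC
F2 | step 3 | 3-ethoxybut-3-en-2-one | C=C(OCC)C(C)=O
F3 | step 3 | 5-ethoxy-1,1,1-trifluorohex-5-ene-2,4-dione | C=C(OCC)C(=O)CC(=O)C(F)(F)F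
F4 | step 3 | 1-diazo-3-ethoxybut-3-en-2-one | C=C(OCC)C(=O)C=[N+]=[N-]
F5 | step 2 | [4-(benzyloxy)-2,6-dimethoxyphenyl]lithium | [Li]c1c(OC)cc(OCc2ccccc2)cc1OC
F6 | step 2 | 1-[4-(benzyloxy)-2,6-dimethoxyphenyl]-2-methoxyethan-1-one | COCC(=O)c1c(OC)cc(OCc2ccccc2)cc1OC
F7 | step 2 | (Z)-1-[4-(benzyloxy)-2,6-dimethoxyphenyl]-2-methoxyvinyl trifluoromethanesulfonate | CO/C=C(\OS(=O)(=O)C(F)(F)F)c1c(OC)cc(OCc2ccccc2)cc1OC
F8 | step 5 | 4-ethoxy-2,4'-dihydroxy-2',6,6'-trimethoxy[1,1'-biphenyl]-3,3'-dicarbaldehyde | CCOc1cc(OC)c(-c2c(OC)c(C=O)c(O)cc2OC)c(O)c1C=O
F9 | step 5 | lithium (4-isopropoxyphenyl)acetylide | [Li]C#Cc1ccc(OC(C)C)cc1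
F10 | step 5 | 1,1'-(4-ethoxy-2,4'-dihydroxy-2',6,6'-trimethoxy[1,1'-biphenyl]-3,3'-diyl)bis[3-(4-isopropoxyphenyl)prop-2-yn-1-ol] (diastereomer mixture) | CCOc1cc(OC)c(-c2c(OC)c(C(O)C#Cc3ccc(OC(C)C)cc3)c(O)cc2OC)c(O)c1C(O)C#Cc4ccc(OC(C)C)cc4
F11 | step 5 | 1,1'-(4-ethoxy-2,4'-dihydroxy-2',6,6'-trimethoxy[1,1'-biphenyl]-3,3'-diyl)bis[3-(4-isopropoxyphenyl)prop-2-yn-1-one] | CCOc1cc(OC)c(-c2c(OC)c(C(=O)C#Cc3ccc(OC(C)C)cc3)c(O)cc2OC)c(O)c1C(=O)C#Cc4ccc(OC(C)C)cc4
F12 | step 7 | 3,3'-diacetyl-4-ethoxy-2',6,6'-trimethoxy[1,1'-biphenyl]-2,4'-diyl bis(4-isopropoxybenzoate) | CCOc1cc(OC)c(-c2c(OC)c(C(C)=O)c(OC(=O)c3ccc(OC(C)C)cc3)cc2OC)c(OC(=O)c3ccc(OC(C)C)cc3)c1C(C)=O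
F13 | step 7 | 1,1'-(4-ethoxy-2,4'-dihydroxy-2',6,6'-trimethoxy[1,1'-biphenyl]-3,3'-diyl)bis[3-(4-isopropoxyphenyl)propane-1,3-dione] | CCOc1cc(OC)c(-c2c(OC)c(C(=O)CC(=O)c3ccc(OC(C)C)cc3)c(O)cc2OC)c(O)c1C(=O)CC(=O)c4ccc(OC(C)C)cc4
F14 | step 8 | 5-hydroxy-6-[5-hydroxy-7-methoxy-4-oxo-2-(4-isopropoxyphenyl)-4H-chromen-8-yl]-7-methoxy-2-(4-isopropoxyphenyl)-4H-chromen-4-one | COc1cc2oc(-c3ccc(OC(C)C)cc3)cc(=O)c2c(O)c1-c1c(OC)cc(O)c2c(=O)cc(-c3ccc(OC(C)C)cc3)oc12
A1 | alternative 1 | 6,6'-dimethoxybiphenyl-2,2',4,4'-tetraol | COc1cc(O)cc(O)c1-c1c(O)cc(O)cc1OC
A2 | alternative 1 | dimethyl (4E,8E)-5,8-dimethoxy-3,10-dioxododeca-4,8-dienedioate | COC(=O)CC(=O)/C=C(/OC)CC\C(OC)=C/C(=O)CC(=O)OC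
A3 | alternative 2 | methylene-bridged 6,8-linked biflavone (O5 of unit 1 to O7 of unit 2) | COc1cc2oc(-c3ccc(OCc4ccccc4)cc3)cc(=O)c2c(OCOc3cc(OC)c4c(=O)cc(-c5ccc(OCc6ccccc6)cc5)oc4c3-7)c17
A4 | alternative 2 | formaldehyde acetal of the 6-iodo and 8-iodo flavones (diiodide) | COc1cc2oc(-c3ccc(OCc4ccccc4)cc3)cc(=O)c2c(OCOc3cc(OC)c4c(=O)cc(-c5ccc(OCc6ccccc6)cc5)oc4c3I)c1I
A5 | alternative 2 | 4'-benzyloxy-5-hydroxy-6-iodo-7-methoxyflavone | COc1cc2oc(-c3ccc(OCc4ccccc4)cc3)cc(=O)c2c(O)c1I
A6 | alternative 2 | 4'-benzyloxy-7-hydroxy-8-iodo-5-methoxyflavone | COc1cc(O)c(I)c2oc(-c3ccc(OCc4ccccc4)cc3)cc(=O)c12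
A7 | alternative 3 | 1-[3-(2-benzyloxy-4,6-dimethoxyphenyl)-6-hydroxy-2,4-dimethoxyphenyl]-3-(4-isopropoxyphenyl)prop-2-yn-1-one | COc1cc(O)c(C(=O)C#Cc2ccc(OC(C)C)cc2)c(OC)c1-c1c(OC)cc(OC)cc1OCc1ccccc1
A8 | alternative 3 | 2'-(benzyloxy)-2,4',6,6'-tetramethoxy-3-(trimethylsilyl)[1,1'-biphenyl]-4-yl trifluoromethanesulfonate | COc1cc(OS(=O)(=O)C(F)(F)F)c([Si](C)(C)C)c(OC)c1-c1c(OC)cc(OC)cc1OCc1ccccc1
A9 | alternative 3 | 3-(4-isopropoxyphenyl)propiolic acid | CC(C)Oc1ccc(C#CC(=O)O)cc1
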